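**Retrosynthetic overview**
- The target comes from its penta-O-benzyl ether by one global hydrogenolysis at the end.
- Key disconnection, C8–CH(CH3)Ar: an 8-bromo-tetra-O-benzylisorhamnetin (C8 as the electrophile) plus 4-(benzyloxy)-3,5-dimethoxystyrene. Chiral CuH turns the styrene in the flask into a secondary benzylic carbanion equivalent, although the same vinylphenol unit normally reacts as a benzylic cation (p-quinone methide) precursor. The C–C bond and the (R) centre are formed in the same step.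
- The bromoflavonol comes from C8-selective bromination, 3-O-benzylation, and 5,7,4'-tri-O-benzylisorhamnetin.
- Ring C is the only ring made (rings A and B are bought): Algar–Flynn–Oyamada closure of a 2'-hydroxychalcone, itself from a Claisen–Schmidt condensation of phloroacetophenone dibenzyl ether with O-benzylvanillin.
- The styrene comes from Wittig methylenation of O-benzylsyringaldehyde.

Assumption 1: 1-[2,4-bis(benzyloxy)-6-hydroxyphenyl]ethan-1-one, 4-(benzyloxy)-3-methoxybenzaldehyde and 4-(benzyloxy)-3,5-dimethoxybenzaldehyde are bought as catalogue compounds.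
Assumption 2: (S)-DTBM-SEGPHOS is named as the ligand antipode that gives the (R) product, by analogy with CuH hydroamination of styrenes and assuming retention in the copper-to-palladium transfer; the first run is checked by chiral HPLC and ECD, and the (R) ligand is used if the sense is the opposite.

**Route**

Step 1
Reactants: 1 1-[2,4-bis(benzyloxy)-6-hydroxyphenyl]ethan-1-one; 2 4-(benzyloxy)-3-methoxybenzaldehyde
Product: 4 (2E)-1-[2,4-bis(benzyloxy)-6-hydroxyphenyl]-3-[4-(benzyloxy)-3-methoxyphenyl]prop-2-en-1-one, via racemic aldol adduct 3 (not isolated)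
Conditions: KOH (50% aq), EtOH/THF, rt, 24 h
Reagents that add atoms: none
Why: Claisen–Schmidt aldol condensation, in which the acetophenone enolate adds to the non-enolisable aldehyde and the aldol 3 dehydrates (E1cB) to the conjugated E-enone, so the carbinol stereocentre of 3 is lost.

Step 2
Reactants: 4 (2E)-1-[2,4-bis(benzyloxy)-6-hydroxyphenyl]-3-[4-(benzyloxy)-3-methoxyphenyl]prop-2-en-1-one
Product: 6 5,7-bis(benzyloxy)-2-[4-(benzyloxy)-3-methoxyphenyl]-3-hydroxy-4H-chromen-4-one, via racemic trans-dihydroflavonol 5 (not isolated)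
Conditions: H2O2 (30% aq), NaOH (aq), MeOH/THF, 0 °C to rt
Reagents that add atoms: hydrogen peroxide, OO
Why: Algar–Flynn–Oyamada reaction, in which the 2'-phenoxide closes ring C onto the enone β-carbon while alkaline H2O2 oxygenates C3 to give trans-dihydroflavonol 5, which is dehydrogenated in the same pot to the flavonol, erasing both transient stereocentres.

Step 3
Reactants: 6 5,7-bis(benzyloxy)-2-[4-(benzyloxy)-3-methoxyphenyl]-3-hydroxy-4H-chromen-4-one
Product: 7 3,5,7-tris(benzyloxy)-2-[4-(benzyloxy)-3-methoxyphenyl]-4H-chromen-4-one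
Conditions: BnBr, K2CO3, DMF, 60 °C
Reagents that add atoms: benzyl bromide, BrCc1ccccc1
Why: Williamson etherification of the only free hydroxyl, which also removes the chelating flavonolate that would otherwise bind copper and palladium in step 6.

Step 4
Reactants: 7 3,5,7-tris(benzyloxy)-2-[4-(benzyloxy)-3-methoxyphenyl]-4H-chromen-4-one
Product: 8 3,5,7-tris(benzyloxy)-2-[4-(benzyloxy)-3-methoxyphenyl]-8-bromo-4H-chromen-4-one
Conditions: NBS (1.05 equiv), DMF, 0 °C to rt, dark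
Reagents that add atoms: N-bromosuccinimide, O=C1CCC(=O)N1Br
Why: electrophilic aromatic bromination of the most electron-rich ring (ring A), which in 5,7-dialkoxyflavones without a free 5-hydroxyl goes to C8 (between O1 and the 7-ether) in preference to C6, here further shielded by two benzyloxy groups.

Step 5
Reactants: 9 4-(benzyloxy)-3,5-dimethoxybenzaldehyde
Product: 10 2-(benzyloxy)-5-ethenyl-1,3-dimethoxybenzene
Conditions: Ph3PCH3Br, KOtBu, THF, 0 °C to rt
Reagents that add atoms: methyltriphenylphosphonium bromide, C[P+](c1ccccc1)(c1ccccc1)c1ccccc1.[Br-]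
Why: Wittig methylenation of a non-enolisable aryl aldehyde with the unstabilised ylide made in the flask.

Step 6
Reactants: 8 3,5,7-tris(benzyloxy)-2-[4-(benzyloxy)-3-methoxyphenyl]-8-bromo-4H-chromen-4-one; 10 2-(benzyloxy)-5-ethenyl-1,3-dimethoxybenzene (1.5 equiv)
Product: 11 3,5,7-tris(benzyloxy)-2-[4-(benzyloxy)-3-methoxyphenyl]-8-{(1R)-1-[4-(benzyloxy)-3,5-dimethoxyphenyl]ethyl}-4H-chromen-4-one
Conditions: Cu(OAc)2 (5 mol %), (S)-DTBM-SEGPHOS (5.5 mol %), [Pd(cinnamyl)Cl]2 (2.5 mol %), BrettPhos (5.5 mol %), MePh2SiH (2 equiv), NaOSiMe3 (2 equiv), THF, rt to 45 °C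
Reagents that add atoms: none
Why: asymmetric Markovnikov hydroarylation of a vinylarene by dual CuH/Pd catalysis, a known reaction type stretched here to a 2,6-dioxygenated aryl bromide: ligand-bound CuH adds across the vinyl group of 10 to give a configurationally defined secondary benzylcopper species, which is transferred stereospecifically to the (BrettPhos)Pd(aryl)Br complex from oxidative addition of the C8–Br bond and reductively eliminated, so the (R) centre is set by catalyst control in the hydrocupration, while the fully substituted 3-alkoxy-γ-pyrone should be too poor a hydride acceptor to compete.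

Step 7
Reactants: 11 3,5,7-tris(benzyloxy)-2-[4-(benzyloxy)-3-methoxyphenyl]-8-{(1R)-1-[4-(benzyloxy)-3,5-dimethoxyphenyl]ethyl}-4H-chromen-4-one
Product: 12 3,5,7-trihydroxy-2-(4-hydroxy-3-methoxyphenyl)-8-[(1R)-1-(4-hydroxy-3,5-dimethoxyphenyl)ethyl]-4H-chromen-4-one
Conditions: H2 (1 atm), Pd/C (10 wt % Pd), THF/MeOH, rt
Reagents that add atoms: none
Why: heterogeneous hydrogenolysis of the five benzyl ethers under neutral conditions, which leaves the methyl ethers, the flavonol C2=C3 bond and the diarylmethine C–C bonds alone and offers no acid that could ionise the benzylic stereocentre.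

**Compound list**

1 | 1-[2,4-bis(benzyloxy)-6-hydroxyphenyl]ethan-1-one | CC(=O)c1c(O)cc(OCc2ccccc2)cc1OCc1ccccc1 | starting material
2 | 4-(benzyloxy)-3-methoxybenzaldehyde | COc1cc(C=O)ccc1OCc1ccccc1 | starting material
3 | 1-[2,4-bis(benzyloxy)-6-hydroxyphenyl]-3-[4-(benzyloxy)-3-methoxyphenyl]-3-hydroxypropan-1-one (racemic aldol adduct, stereocentre undefined, not isolated) | COc1cc(C(O)CC(=O)c2c(O)cc(OCc3ccccc3)cc2OCc2ccccc2)ccc1OCc1ccccc1 | intermediate
4 | (2E)-1-[2,4-bis(benzyloxy)-6-hydroxyphenyl]-3-[4-(benzyloxy)-3-methoxyphenyl]prop-2-en-1-one | COc1cc(/C=C/C(=O)c2c(O)cc(OCc3ccccc3)cc2OCc2ccccc2)ccc1OCc1ccccc1 | intermediate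
5 | rac-(2R,3R)-5,7-bis(benzyloxy)-2-[4-(benzyloxy)-3-methoxyphenyl]-3-hydroxy-2,3-dihydro-4H-chromen-4-one (racemic trans-dihydroflavonol, one enantiomer drawn, not isolated) | O=C1[C@H](O)[C@@H](c2ccc(OCc3ccccc3)c(OC)c2)Oc2cc(OCc3ccccc3)cc(OCc3ccccc3)c12 | intermediate
6 | 5,7-bis(benzyloxy)-2-[4-(benzyloxy)-3-methoxyphenyl]-3-hydroxy-4H-chromen-4-one | COc1cc(-c2oc3cc(OCc4ccccc4)cc(OCc4ccccc4)c3c(=O)c2O)ccc1OCc1ccccc1 | intermediate
7 | 3,5,7-tris(benzyloxy)-2-[4-(benzyloxy)-3-methoxyphenyl]-4H-chromen-4-one | COc1cc(-c2oc3cc(OCc4ccccc4)cc(OCc4ccccc4)c3c(=O)c2OCc2ccccc2)ccc1OCc1ccccc1 | intermediate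
8 | 3,5,7-tris(benzyloxy)-2-[4-(benzyloxy)-3-methoxyphenyl]-8-bromo-4H-chromen-4-one | COc1cc(-c2oc3c(Br)c(OCc4ccccc4)cc(OCc4ccccc4)c3c(=O)c2OCc2ccccc2)ccc1OCc1ccccc1 | intermediate
9 | 4-(benzyloxy)-3,5-dimethoxybenzaldehyde | COc1cc(C=O)cc(OC)c1OCc1ccccc1 | starting material
10 | 2-(benzyloxy)-5-ethenyl-1,3-dimethoxybenzene | COc1cc(C=C)cc(OC)c1OCc1ccccc1 | intermediate
11 | 3,5,7-tris(benzyloxy)-2-[4-(benzyloxy)-3-methoxyphenyl]-8-{(1R)-1-[4-(benzyloxy)-3,5-dimethoxyphenyl]ethyl}-4H-chromen-4-one | COc1cc(-c2oc3c([C@H](C)c4cc(OC)c(OCc5ccccc5)c(OC)c4)c(OCc4ccccc4)cc(OCc4ccccc4)c3c(=O)c2OCc2ccccc2)ccc1OCc1ccccc1 | intermediate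
12 | 3,5,7-trihydroxy-2-(4-hydroxy-3-methoxyphenyl)-8-[(1R)-1-(4-hydroxy-3,5-dimethoxyphenyl)ethyl]-4H-chromen-4-one | COc1cc(-c2oc3c([C@H](C)c4cc(OC)c(O)c(OC)c4)c(O)cc(O)c3c(=O)c2O)ccc1O | target

**Totals**
Total step count: 7. Longest linear sequence: 6 (steps 1, 2, 3, 4, 6, 7); step 5 is the convergent branch.

**Steps most likely to fail, with fallbacks**

Step 6. The C8 bromide is flanked by two oxygen substituents and is electron-rich, so transfer of the secondary benzyl group to palladium may be slow. Hydrodebromination of 8, reduction of 10 to the ethylarene, or hydride attack on the pyrone could then take over. The fallback sets out from 8 and 10 and comes back at 11.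
- Tsuji–Wacker oxidation of 10 (PdCl2, CuCl, O2, DMF/H2O) gives 1-[4-(benzyloxy)-3,5-dimethoxyphenyl]ethan-1-one F1.
- Condensation with TsNHNH2 (MeOH, 60 °C) gives N'-{(1E)-1-[4-(benzyloxy)-3,5-dimethoxyphenyl]ethylidene}-4-methylbenzenesulfonohydrazide F2.
- Barluenga coupling of F2 with 8 (Pd2(dba)3, XPhos, LiOtBu, dioxane, 100 °C) runs through the diazoalkane 2-(benzyloxy)-5-(1-diazoethyl)-1,3-dimethoxybenzene F3, which is not isolated. A palladium carbene forms, the C8 aryl group migrates onto it, and β-hydride elimination gives 3,5,7-tris(benzyloxy)-2-[4-(benzyloxy)-3-methoxyphenyl]-8-{1-[4-(benzyloxy)-3,5-dimethoxyphenyl]ethenyl}-4H-chromen-4-one F4. The carbonyl carbon still enters as a nucleophile, and this step tolerates hindered aryl halides far better.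
- Asymmetric hydrogenation of F4 (H2 50 bar, [Ir(cod)((S)-tBu-PHOX)][B(C6H3(CF3)2)4], CH2Cl2, ligand antipode chosen by screening) sets the (R) centre and gives 11. The benzyl ethers survive the homogeneous catalyst.

Step 2. 2'-Hydroxychalcones with a 6'-alkoxy group can divert to aurones under Algar–Flynn–Oyamada conditions. The fallback sets out from 4 and comes back at 6.
- I2 (10 mol %) in DMSO at 120 °C closes ring C oxidatively to 5,7-bis(benzyloxy)-2-[4-(benzyloxy)-3-methoxyphenyl]-4H-chromen-4-one F5.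
- Dimethyldioxirane in acetone/CH2Cl2 at 0 °C epoxidises the C2=C3 bond to the racemic cis-fused epoxide 4,6-bis(benzyloxy)-1a-[4-(benzyloxy)-3-methoxyphenyl]-1a,7a-dihydro-7H-oxireno[2,3-b]chromen-7-one F6, which is not isolated.
- Catalytic p-TsOH opens the epoxide and the product tautomerises to flavonol 6.

Step 4. Bromination of 7 may give C6/C8 mixtures or a dibromide. The fallback moves the halogenation to the acetophenone, sets out from 1 and 2, and comes back at 8.
- NBS in MeCN at 0 °C brominates 1 ortho to the free, hydrogen-bonded hydroxyl (the para position lies between two benzyloxy groups) to give 1-[4,6-bis(benzyloxy)-3-bromo-2-hydroxyphenyl]ethan-1-one F7.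
- Claisen–Schmidt condensation with 2 (KOH, EtOH/THF) passes through the racemic aldol 1-[4,6-bis(benzyloxy)-3-bromo-2-hydroxyphenyl]-3-[4-(benzyloxy)-3-methoxyphenyl]-3-hydroxypropan-1-one F8 (not isolated) to (2E)-1-[4,6-bis(benzyloxy)-3-bromo-2-hydroxyphenyl]-3-[4-(benzyloxy)-3-methoxyphenyl]prop-2-en-1-one F9.
- Alkaline H2O2 takes F9 through the racemic trans compound rac-(2R,3R)-5,7-bis(benzyloxy)-2-[4-(benzyloxy)-3-methoxyphenyl]-8-bromo-3-hydroxy-2,3-dihydro-4H-chromen-4-one F10 (not isolated) to 5,7-bis(benzyloxy)-2-[4-(benzyloxy)-3-methoxyphenyl]-8-bromo-3-hydroxy-4H-chromen-4-one F11. Ring closure through the phenol oxygen next to the bromine fixes the halogen at C8.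
- Benzylation of F11 (BnBr, K2CO3, DMF) gives 8.

**Further compounds**

F1 | step 6 | 1-[4-(benzyloxy)-3,5-dimethoxyphenyl]ethan-1-one | CC(=O)c1cc(OC)c(OCc2ccccc2)c(OC)c1
F2 | step 6 | N'-{(1E)-1-[4-(benzyloxy)-3,5-dimethoxyphenyl]ethylidene}-4-methylbenzenesulfonohydrazide | C/C(=N\NS(=O)(=O)c1ccc(C)cc1)c1cc(OC)c(OCc2ccccc2)c(OC)c1
F3 | step 6 | 2-(benzyloxy)-5-(1-diazoethyl)-1,3-dimethoxybenzene | CC(=[N+]=[N-])c1cc(OC)c(OCc2ccccc2)c(OC)c1
F4 | step 6 | 3,5,7-tris(benzyloxy)-2-[4-(benzyloxy)-3-methoxyphenyl]-8-{1-[4-(benzyloxy)-3,5-dimethoxyphenyl]ethenyl}-4H-chromen-4-one | COc1cc(-c2oc3c(C(=C)c4cc(OC)c(OCc5ccccc5)c(OC)c4)c(OCc4ccccc4)cc(OCc4ccccc4)c3c(=O)c2OCc2ccccc2)ccc1OCc1ccccc1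
F5 | step 2 | 5,7-bis(benzyloxy)-2-[4-(benzyloxy)-3-methoxyphenyl]-4H-chromen-4-one | COc1cc(-c2cc(=O)c3c(OCc4ccccc4)cc(OCc4ccccc4)cc3o2)ccc1OCc1ccccc1
F6 | step 2 | 4,6-bis(benzyloxy)-1a-[4-(benzyloxy)-3-methoxyphenyl]-1a,7a-dihydro-7H-oxireno[2,3-b]chromen-7-one (racemic, cis-fused, one enantiomer drawn) | O=C1c2c(OCc3ccccc3)cc(OCc3ccccc3)cc2O[C@]2(c3ccc(OCc4ccccc4)c(OC)c3)O[C@H]12
F7 | step 4 | 1-[4,6-bis(benzyloxy)-3-bromo-2-hydroxyphenyl]ethan-1-one | CC(=O)c1c(O)c(Br)c(OCc2ccccc2)cc1OCc1ccccc1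
F8 | step 4 | 1-[4,6-bis(benzyloxy)-3-bromo-2-hydroxyphenyl]-3-[4-(benzyloxy)-3-methoxyphenyl]-3-hydroxypropan-1-one (racemic, stereocentre undefined) | COc1cc(C(O)CC(=O)c2c(O)c(Br)c(OCc3ccccc3)cc2OCc2ccccc2)ccc1OCc1ccccc1
F9 | step 4 | (2E)-1-[4,6-bis(benzyloxy)-3-bromo-2-hydroxyphenyl]-3-[4-(benzyloxy)-3-methoxyphenyl]prop-2-en-1-one | COc1cc(/C=C/C(=O)c2c(O)c(Br)c(OCc3ccccc3)cc2OCc2ccccc2)ccc1OCc1ccccc1
F10 | step 4 | rac-(2R,3R)-5,7-bis(benzyloxy)-2-[4-(benzyloxy)-3-methoxyphenyl]-8-bromo-3-hydroxy-2,3-dihydro-4H-chromen-4-one (racemic trans, one enantiomer drawn) | O=C1[C@H](O)[C@@H](c2ccc(OCc3ccccc3)c(OC)c2)Oc2c(Br)c(OCc3ccccc3)cc(OCc3ccccc3)c12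
F11 | step 4 | 5,7-bis(benzyloxy)-2-[4-(benzyloxy)-3-methoxyphenyl]-8-bromo-3-hydroxy-4H-chromen-4-one | COc1cc(-c2oc3c(Br)c(OCc4ccccc4)cc(OCc4ccccc4)c3c(=O)c2O)ccc1OCc1ccccc1
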